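The oxolane (O1, C2–C5) is disconnected to a cyclopropane. C3, C4 and C5 are the three-membered ring of a 4-aryl-3-oxabicyclo[3.1.0]hexan-2-one; C2 and O1 are the C=O of O-benzylvanillin. MgI2 opens the cyclopropane at its CH2, the lactone enolate adds to the aldehyde and the aldolate oxygen displaces iodide: one operation inserts two atoms, forms C2–C3 and O1–C5 and gives a cis-fused furofuranone. The feature used is that the C3 hydroxymethyl and the C4 aryl carbinol are one masked γ-lactone, which activates the cyclopropane, forces the 3,4-cis relation and is opened by LiAlH4 at the end. The precursor is a vinyl-addition product of the same aldehyde, cyclopropanated through its diazoacetate.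

Key step: step 4

Remark: the SMILES is read as the (2R,3S,4S)-oxolane (aryl and CH2OH trans, CH2OH and carbinol side chain cis) with an (R)-carbinol; both phenols are carried as benzyl ethers.

Step 1
Reactants: 1 4-(benzyloxy)-3-methoxybenzaldehyde (O-benzylvanillin)
Product: 2 (R)-1-[4-(benzyloxy)-3-methoxyphenyl]prop-2-en-1-ol
Conditions: Zn(CH=CH2)2 (from CH2=CHMgBr and ZnCl2, Mg salts precipitated with 1,4-dioxane), (+)-3-exo-(dimethylamino)isoborneol [(+)-DAIB, 5 mol %], toluene/Et2O, 0 °C; aq. NH4Cl
Reagents that add atoms: divinylzinc, C=C[Zn]C=C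
Why: Amino-alcohol-catalysed enantioselective addition of a vinylzinc reagent to an aryl aldehyde; the (+)-antipode of DAIB, whose (−)-form gives (S)-carbinols from aryl aldehydes, should set the R carbinol centre.

Step 2
Reactants: 2 (R)-1-[4-(benzyloxy)-3-methoxyphenyl]prop-2-en-1-ol
Product: 3 (R)-1-[4-(benzyloxy)-3-methoxyphenyl]prop-2-en-1-yl 2-diazoacetate
Conditions: TsNHN=CHCOCl, PhNMe2, CH2Cl2, 0 °C; then Et3N, 0 °C to rt
Reagents that add atoms: glyoxylic acid chloride p-toluenesulfonylhydrazone, Cc1ccc(cc1)S(=O)(=O)NN=CC(Cl)=O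
Why: Diazoacetate synthesis by O-acylation with the acid chloride tosylhydrazone and base-induced loss of sulfinate (Bamford–Stevens-type elimination); the carbinol centre is not touched and the buffered medium should avoid ionisation of the electron-rich allylic ester.

Step 3
Reactants: 3 (R)-1-[4-(benzyloxy)-3-methoxyphenyl]prop-2-en-1-yl 2-diazoacetate
Product: 4 (1S,4R,5R)-4-[4-(benzyloxy)-3-methoxyphenyl]-3-oxabicyclo[3.1.0]hexan-2-one
Conditions: Rh2(5R-MEPY)4 (dirhodium tetrakis[methyl (5R)-2-oxopyrrolidine-5-carboxylate], 1 mol %), CH2Cl2, reflux, slow addition of 3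
Reagents that add atoms: none
Why: Intramolecular cyclopropanation of an allylic diazoacetate through a rhodium carbene; the 5R-carboxamidate catalyst favours the (1S,5R) bicycle and the R carbinol centre places its aryl on the convex face anti to the cyclopropane CH2, so catalyst and substrate should be matched and C1 and C5 are set together.

Step 4
Reactants: 4 (1S,4R,5R)-4-[4-(benzyloxy)-3-methoxyphenyl]-3-oxabicyclo[3.1.0]hexan-2-one; 1 4-(benzyloxy)-3-methoxybenzaldehyde
Product: 7 (1R,4R,5S,8R)-4,8-bis[4-(benzyloxy)-3-methoxyphenyl]-3,7-dioxabicyclo[3.3.0]octan-2-one, via magnesium iodo-enolate 5 (not isolated), via magnesium iodo-aldolate 6 (not isolated)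
Conditions: 1 (1.5 equiv), MgI2 (1.0 equiv), THF, 75 °C, sealed tube
Reagents that add atoms: none
Why: Proposed new method: Mg2+ binds the lactone carbonyl and iodide opens the cyclopropane by SN2 at the unsubstituted C6, cleaving the exocyclic C1–C6 bond that overlaps with the carbonyl π system, to give iodo enolate 5; aldol addition to 1 gives aldolate 6, whose alkoxide displaces iodide and returns MgI2. The closest known reactions are the MgI2-mediated ring expansion of carbonyl-activated cyclopropanes (spirocyclopropyl oxindoles, cyclopropyl ketones) with imines to pyrrolidines and the iodide-induced ring-opening aldol reaction of cyclopropyl ketones; new are a lactone as the only activating group and an aldehyde as the two-atom partner. The oxolane closes by 5-exo-tet O-alkylation, so the three cyclopropane carbons end as C1, C5 and C6 of 7 and the aldehyde supplies C8 and O7. C1 (ring fusion) is controlled by the fused lactone, because only the aldolate with the carbinol carbon cis to CH2I can close and the magnesium aldolates should interconvert by retro-aldol reaction, while C8 is expected to carry its aryl exo because in the product-determining closure the aryl stays on the convex face away from the lactone carbonyl. The step needs attack at CH2 (not at C5 or at the benzylic lactone C4–O bond) and ring closure faster than dehydration of the aldolate; the first is secured by sterics and orbital alignment, the second by the intramolecular primary iodide. C4 and C5 are not touched.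

Step 5
Reactants: 7 (1R,4R,5S,8R)-4,8-bis[4-(benzyloxy)-3-methoxyphenyl]-3,7-dioxabicyclo[3.3.0]octan-2-one
Product: 8 (R)-[4-(benzyloxy)-3-methoxyphenyl]{(3S,4S,5R)-5-[4-(benzyloxy)-3-methoxyphenyl]-4-(hydroxymethyl)oxolan-3-yl}methanol
Conditions: LiAlH4, THF, 0 °C; aq. NaOH work-up
Reagents that add atoms: none
Why: Hydride reduction of the γ-lactone to the 1,4-diol; no bond to a stereocentre is broken, so the lactone carbonyl becomes the C3 hydroxymethyl group and the lactone oxygen the free R carbinol.

Step 6
Reactants: 8 (R)-[4-(benzyloxy)-3-methoxyphenyl]{(3S,4S,5R)-5-[4-(benzyloxy)-3-methoxyphenyl]-4-(hydroxymethyl)oxolan-3-yl}methanol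
Product: 9 (R)-(4-hydroxy-3-methoxyphenyl)[(3S,4S,5R)-5-(4-hydroxy-3-methoxyphenyl)-4-(hydroxymethyl)oxolan-3-yl]methanol
Conditions: H2 (1 atm), 10% Pd/C, EtOAc/MeOH, rt, stopped after 2 equiv H2
Reagents that add atoms: none
Why: Hydrogenolysis of the two aryl benzyl ethers over palladium; under neutral conditions these should cleave faster than the benzylic C–O bonds of the oxolane and the carbinol.

Compound list
1 | 4-(benzyloxy)-3-methoxybenzaldehyde (O-benzylvanillin) | COc1cc(C=O)ccc1OCc1ccccc1 | starting material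
2 | (R)-1-[4-(benzyloxy)-3-methoxyphenyl]prop-2-en-1-ol | C=C[C@@H](O)c1ccc(OCc2ccccc2)c(OC)c1 | intermediate
3 | (R)-1-[4-(benzyloxy)-3-methoxyphenyl]prop-2-en-1-yl 2-diazoacetate | C=C[C@@H](OC(=O)C=[N+]=[N-])c1ccc(OCc2ccccc2)c(OC)c1 | intermediate
4 | (1S,4R,5R)-4-[4-(benzyloxy)-3-methoxyphenyl]-3-oxabicyclo[3.1.0]hexan-2-one (aryl trans to the cyclopropane CH2) | O=C1O[C@@H](c3ccc(OCc4ccccc4)c(OC)c3)[C@@H]2C[C@H]12 | intermediate
5 | iodomagnesium enolate of (4R,5R)-5-[4-(benzyloxy)-3-methoxyphenyl]-4-(iodomethyl)oxolan-2-one (not isolated) | I[Mg]OC1=C[C@@H](CI)[C@H](c2ccc(OCc3ccccc3)c(OC)c2)O1 | intermediate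
6 | iodomagnesium alkoxide of (3R,4R,5R)-5-[4-(benzyloxy)-3-methoxyphenyl]-3-{(R)-[4-(benzyloxy)-3-methoxyphenyl](hydroxy)methyl}-4-(iodomethyl)oxolan-2-one (not isolated) | O=C1O[C@@H](c2ccc(OCc3ccccc3)c(OC)c2)[C@H](CI)[C@@H]1[C@@H](O[Mg]I)c4ccc(OCc5ccccc5)c(OC)c4 | intermediate
7 | (1R,4R,5S,8R)-4,8-bis[4-(benzyloxy)-3-methoxyphenyl]-3,7-dioxabicyclo[3.3.0]octan-2-one (cis-fused, both aryl groups exo) | O=C1O[C@@H](c3ccc(OCc4ccccc4)c(OC)c3)[C@@H]2CO[C@@H](c5ccc(OCc6ccccc6)c(OC)c5)[C@H]12 | intermediate
8 | (R)-[4-(benzyloxy)-3-methoxyphenyl]{(3S,4S,5R)-5-[4-(benzyloxy)-3-methoxyphenyl]-4-(hydroxymethyl)oxolan-3-yl}methanol | COc1cc([C@H](O)[C@@H]2CO[C@@H](c3ccc(OCc4ccccc4)c(OC)c3)[C@@H]2CO)ccc1OCc1ccccc1 | intermediate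
9 | (R)-(4-hydroxy-3-methoxyphenyl)[(3S,4S,5R)-5-(4-hydroxy-3-methoxyphenyl)-4-(hydroxymethyl)oxolan-3-yl]methanol | COc1cc([C@H](O)[C@@H]2CO[C@@H](c3ccc(O)c(OC)c3)[C@@H]2CO)ccc1O | target

Total step count: 6. Longest linear sequence: 6 steps (1 → 2 → 3 → 4 → 7 → 8 → 9; aldehyde 1 enters a second time in step 4).

Steps most likely to fail

Step 4. The singly activated cyclopropane may resist iodide opening, the aldolate may dehydrate before it closes, or the aryl may end on the concave face at C8. The fallback uses known reactions, sets out from 1 and comes back at 7.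
- A hetero-Diels–Alder reaction of 1 with trans-1-methoxy-3-(trimethylsilyloxy)buta-1,3-diene under BINOL/Ti(OiPr)4 catalysis (antipode chosen for the R product, TFA work-up) would give (R)-2-[4-(benzyloxy)-3-methoxyphenyl]-2,3-dihydro-4H-pyran-4-one F1.
- Conjugate reduction with LiBH(sBu)3 and trapping of the enolate with a second equivalent of 1 would give the anti aldol adduct, the 2,5-trans tetrahydropyran-4-one F2. The facial selectivity of this aldol is not secured, so any cis isomer is separated.
- Silylation (TBSOTf, 2,6-lutidine) would give the silyl ether F3.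
- Diazo transfer at the remaining CH2 after trifluoroacetyl activation (LiN(SiMe3)2, CF3CO2CH2CF3; then MsN3, Et3N) would give the diazo ketone F4.
- Photochemical Wolff rearrangement in MeOH would contract the pyranone to the methyl oxolane-3-carboxylate F5, with retention at the migrating carbon; the ring carbonyl carbon becomes the ester carbon.
- TBAF, then DBU, would remove the silyl group, epimerise the ester-bearing carbon and close the lactone to 7.

Step 3. The aryl may end syn to the cyclopropane CH2 (poor facial selectivity), the electron-rich allylic ester may ionise and transpose, or the carbene may abstract the doubly activated carbinol hydrogen or add to the arene. The fallback sets out from 2 and comes back at 4.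
- Acryloyl chloride/Et3N would give the acrylate (R)-1-[4-(benzyloxy)-3-methoxyphenyl]prop-2-en-1-yl prop-2-enoate F6.
- Ring-closing metathesis with the second-generation Grubbs catalyst would give the butenolide (R)-5-[4-(benzyloxy)-3-methoxyphenyl]furan-2(5H)-one F7.
- Pd(OAc)2-catalysed cyclopropanation with CH2N2 (Et2O, 0 °C, neutral) would add CH2 to the face anti to the aryl and give 4.

Step 1. Residual magnesium salts or uncatalysed background addition may erode the enantioselectivity. The fallback sets out from 1 and comes back at 2.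
- CH2=CHMgBr in THF would give racemic 1-[4-(benzyloxy)-3-methoxyphenyl]prop-2-en-1-ol F8.
- Sharpless kinetic resolution (Ti(OiPr)4, D-(−)-diisopropyl tartrate, tBuOOH, 4 Å MS, CH2Cl2, −20 °C) would epoxidise the S enantiomer and leave 2.

Further compounds
F1 | step 4 | (R)-2-[4-(benzyloxy)-3-methoxyphenyl]-2,3-dihydro-4H-pyran-4-one | O=C1C[C@H](c2ccc(OCc3ccccc3)c(OC)c2)OC=C1
F2 | step 4 | (2R,5S)-2-[4-(benzyloxy)-3-methoxyphenyl]-5-{(R)-[4-(benzyloxy)-3-methoxyphenyl](hydroxy)methyl}tetrahydro-4H-pyran-4-one | O=C1C[C@H](c2ccc(OCc3ccccc3)c(OC)c2)OC[C@H]1[C@@H](O)c4ccc(OCc5ccccc5)c(OC)c4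
F3 | step 4 | tert-butyldimethylsilyl ether of F2 | O=C1C[C@H](c2ccc(OCc3ccccc3)c(OC)c2)OC[C@H]1[C@@H](O[Si](C)(C)C(C)(C)C)c4ccc(OCc5ccccc5)c(OC)c4
F4 | step 4 | 3-diazo derivative of F3 (diazo group on the ring carbon between the ketone and the aryl-bearing carbon) | O=C1C(=[N+]=[N-])[C@H](c2ccc(OCc3ccccc3)c(OC)c2)OC[C@H]1[C@@H](O[Si](C)(C)C(C)(C)C)c4ccc(OCc5ccccc5)c(OC)c4
F5 | step 4 | methyl (2R,4S)-2-[4-(benzyloxy)-3-methoxyphenyl]-4-{(R)-[4-(benzyloxy)-3-methoxyphenyl](tert-butyldimethylsilyloxy)methyl}oxolane-3-carboxylate (C3 epimers) | COC(=O)C1[C@H](c2ccc(OCc3ccccc3)c(OC)c2)OC[C@H]1[C@@H](O[Si](C)(C)C(C)(C)C)c4ccc(OCc5ccccc5)c(OC)c4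
F6 | step 3 | (R)-1-[4-(benzyloxy)-3-methoxyphenyl]prop-2-en-1-yl prop-2-enoate | C=CC(=O)O[C@H](C=C)c1ccc(OCc2ccccc2)c(OC)c1
F7 | step 3 | (R)-5-[4-(benzyloxy)-3-methoxyphenyl]furan-2(5H)-one | O=C1C=C[C@H](c2ccc(OCc3ccccc3)c(OC)c2)O1
F8 | step 1 | racemic 1-[4-(benzyloxy)-3-methoxyphenyl]prop-2-en-1-ol | C=CC(O)c1ccc(OCc2ccccc2)c(OC)c1
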